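## Structural features

The target is a single benzene ring (ring A) with four substituents: a carboxylic acid on C1, a phenolic hydroxyl on C2, a methoxy group on C4 and, on C6, a thirteen-carbon chain joined through its C1′ methylene, with a ketone at C2′ and a primary alcohol at C13′. There is no second ring and no stereocentre, so no stereocentres stand next to each other and the problem is one of regiochemistry and chemoselectivity. The real difficulty is the contiguous C2–C1–C6 pattern, in which the carboxyl sits between the phenol and the chain. Added to this, the two ring oxygens must be told apart (free OH ortho to the acid, methyl ether para to it) and the chain carbonyl must sit exactly on the homobenzylic carbon C2′. The molecule is fragile in several ways: the C1′ methylene lies between arene and ketone and enolises easily, the enol oxygen is within reach of the carboxyl carbon so that acid or dehydrating conditions close an isocoumarin, and an electron-rich salicylic acid can lose CO2 on heating in acid. Strong base on a carboxylic ester next to this ketone invites acyl transfer to the enolate, and the free ring carbons C3 and C5 are nucleophilic towards halogenating oxidants and carbocations. The key step uses the fact that the carboxyl carbon and C2′ are 1,5-related through C1, C6 and C1′, so an oxygen on C2′ and the carboxyl carbon are the two ends of a six-membered ring. A C2′ alcohol can therefore hold palladium at the C1–H bond and become the ring oxygen of a 3,4-dihydroisocoumarin once CO is taken up. With both ring oxygens as methyl ethers the arene has a mirror plane through C6 and C3, which makes C1 and C5 identical.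

## Logic of the disconnections

15 ⇒ 14. The O–Si bond of the terminal alcohol is cut last. The silyl ether is the only group left, and fluoride acts on 14 as its carboxylate and phenoxide, which offer no electrophile to the enolisable ketone. The demand is a cold, mild acidification afterwards so that the keto acid does not dehydrate.

14 ⇒ 13. Two C–O bonds are cut together: the benzyl–oxygen bond of the ester and the methyl–oxygen bond of the ether ortho to the carbonyl. One Lewis acid does both, which saves a separate ester hydrolysis under base next to the ketone. The forward step must distinguish the C2 ether from the C4 ether (chelation does this), must intercept the benzyl cation, and must leave the silyl ether and the ketone alone at low temperature.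

13 ⇒ 12. The C2′ carbonyl is taken back to the secondary alcohol. This is an oxidation-level change only, but it is the price of having an oxygen on C2′ that can direct a metal. The forward oxidation must be neutral and fast, because 12 can close back to 10.

12 ⇒ 10 (through 11). The carboxyl carbon is reconnected to the C2′ oxygen. This converts an open arene with three adjacent substituents into a bicyclic lactone that a single C–H functionalisation can make. The forward opening must be irreversible (hydroxide, giving 11) and the carboxylate must be alkylated without passing through the free hydroxy acid.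

10 ⇒ 8 + 9. The bond from C1 to the carbonyl carbon and the acyl–oxygen bond of the lactone are cut, so the carboxyl carbon leaves as 9. The gain is large: 8 has a symmetric, unfunctionalised 3,5-dimethoxyphenyl ring and is made by carbonyl chemistry alone. The forward step must palladate ortho to the chain and not between the methoxy groups, and must carbonylate faster than it oxidises the secondary alcohol.

8 ⇒ 7. The C2′–H bond is cut (ketone reduction). No stereocontrol is asked for, because the carbinol centre is erased in going from 12 to 13.

7 ⇒ 5 + 6. The C2′–C3′ bond is cut next to the carbonyl, dividing the molecule into an arylacetyl unit and the C11 chain. The forward addition must stop at the ketone (chelated tetrahedral adduct) and must outrun deprotonation of the acidic benzylic position of 5.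

5 ⇒ 3 (through 4), and 6 ⇒ 2 ⇒ 1. The amide C–N bond, the C–Mg bond and the O–Si bond are cut to reach the two purchased building blocks 3 and 1. The silyl group on 2 is chosen for its resistance to Grignard formation, to the hot, acetic-acid-releasing carbonylation and to brief BCl3.

## Other disconnections considered

Alternative 1: The cut is the ring bond C1–C6, so ring A is assembled from an open polycarbonyl chain. In the forward sense the diketo-dioxinone A1 is treated with Et3N and then mild acid. The dioxinone carbon next to the lactone carbonyl adds to the distal ketone, water is lost and the benzodioxinone A2 is formed. In its favour, the two ring oxygens come out already differentiated: the C2 oxygen is tied up with the carboxyl in the acetonide and the C4 hydroxyl is free for methylation. On this point it is better than the chosen plan, which needs a chelation-controlled demethylation. It also carries C2′ at the ketone level as a ketal, so it is better in redox economy, since the chosen plan reduces and re-oxidises that carbon. It needs no transition metal and no CO. Against it here, A1 must be built by two C-acylations of dioxinone enolates with strong base, and the side-chain acyl donor needs several steps of its own. The dioxolane sits β to the distal ketone, so the enolate formed under Et3N can expel alkoxide. Once acid frees that ketone the chain offers a fourth carbonyl and other aldol modes. After A2 come O-methylation, hot hydroxide to open the benzodioxinone, and acid to remove ketal and silyl ether, which exposes the free keto acid to the isocoumarin closure. In comparison, the chosen plan closes its ring by a tethered metalation with only one possible site, whereas this aldol aromatisation depends on one of several enolate pathways winning. On step count the chosen plan (eight in the longest line) should be shorter, as the route through A1 is estimated at ten or more.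

Alternative 2: The cut is the C6–C1′ bond together with the enol-lactone C–O bond. In the forward sense 2,4-dimethoxybenzoic acid A3 and the acyl sulfoxonium ylide A4 react under [Cp*RhCl2]2 and AgSbF6 (trivalent rhodium). Carboxylate-directed ortho C–H rhodation, carbene formation from the ylide with loss of the sulfoxide, and migratory insertion give the ortho-acylmethyl acid, which closes to the isocoumarin A5. In its favour, the carboxyl group is already in place and is the directing group, so no CO is needed. A3 has a single ortho C–H, so regiocontrol is the equal of the symmetry argument in the chosen plan. A5 holds C2′ at the ketone level as an enol lactone, so hydroxide opens it directly to the keto acid with no alcohol oxidation and no ester detour. It is therefore better in redox economy and probably better in step economy, at about six or seven steps against nine. Against it here, the C–H bond to be broken is meta to both methoxy groups and ortho-methoxybenzoic acids bind the metal less well. Alkyl acyl ylides are less reactive than aryl ones, and a silyl ether must survive a hot, Lewis-acidic cationic rhodium medium. The route still needs the same chelation-controlled demethylation, and its last step is the opening of a phenoxide-deactivated 8-hydroxyisocoumarin followed by a delicate acidification. In comparison, both plans are directed C–H functionalisations that close the same six-membered lactone. The alternative forms the bond to the chain, the chosen plan the bond to the carboxyl carbon. The chosen plan has the advantage of cheap palladium and of a precursor made entirely by robust carbonyl chemistry, but its lactone opening is a weakness that this alternative does not have.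

Alternative 3: The cuts are the ring bonds C1–C2 and C5–C6. In the forward sense the ketene-acetal diene A6 and the ynoate A7 are heated. A Diels–Alder addition is followed by loss of methanol to give the salicylate A8. In its favour, the polarisation of diene and dienophile fixes the orientation, so the free phenol, the methyl ether and the ester appear in the right places at once. This is better than the chosen plan on oxygen differentiation, and equal or better in using no transition metal. The ketone is carried as a dithiane at the correct oxidation level. Against it here, a 2-alkynoate with an alkyl group on its β-carbon is a sluggish dienophile, and the long heating it needs is hard on the moisture-sensitive diene A6. The propargylic methylene of A7 between alkyne and dithiane can isomerise to an allene. The dithiane must later be removed with halonium sources, hypervalent iodine reagents or HgCl2 (divalent mercury), to all of which the electron-rich phenol ring is exposed. The hindered methyl salicylate must finally be saponified with strong base beside the enolisable ketone, a step the chosen plan avoids through its benzyl ester. In comparison, step counts should be similar (about eight or nine). The cycloaddition is a less certain ring-forming step than the tethered carbonylation, and the end game is harsher than that of the chosen plan.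

Key step: step 5

Remark on the chemistry: the target is taken as the open-chain keto acid that its SMILES shows. The carbinol centre carried from 8 to 12 is racemic and is destroyed in step 7, so no enantiocontrol is planned.

## Route

Step 1
Reactants: 1 11-bromoundecan-1-ol
Product: 2 tert-butyl[(11-bromoundecyl)oxy]diphenylsilane
Conditions: TBDPSCl, imidazole, CH2Cl2, 0 °C → rt
Reagents that add atoms: tert-butyl(chloro)diphenylsilane, CC(C)(C)[Si](Cl)(c1ccccc1)c1ccccc1
Why: Imidazole-promoted silylation of a primary alcohol; the mild, weakly basic medium leaves the primary bromide untouched, and the bulky TBDPS ether is chosen because it should withstand Grignard formation, NaBH4, the hot carbonylation medium and brief BCl3.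

Step 2
Reactants: 3 3,5-dimethoxyphenylacetic acid
Product: 5 2-(3,5-dimethoxyphenyl)-N-methoxy-N-methylacetamide, via acyl imidazole 4 (not isolated)
Conditions: CDI, CH2Cl2, rt; then MeNH(OMe)·HCl, rt
Reagents that add atoms: 1,1'-carbonyldiimidazole, O=C(n1ccnc1)n1ccnc1 (imidazolyl group, in intermediate 4 only); N,O-dimethylhydroxylamine hydrochloride, CNOC.Cl
Why: Carboxyl activation as the acyl imidazole followed by aminolysis (Weinreb amide synthesis); no strong base is present, so the acidic benzylic position is not disturbed.

Step 3
Reactants: 2 tert-butyl[(11-bromoundecyl)oxy]diphenylsilane; 5 2-(3,5-dimethoxyphenyl)-N-methoxy-N-methylacetamide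
Product: 7 13-[(tert-butyldiphenylsilyl)oxy]-1-(3,5-dimethoxyphenyl)tridecan-2-one, via Grignard reagent 6 (not isolated)
Conditions: Mg, cat. I2, THF, 50 °C; then 5, THF, 0 °C → rt; aq. NH4Cl
Reagents that add atoms: magnesium, [Mg] (in intermediate 6 only)
Why: Grignard formation from a primary bromide and Weinreb ketone synthesis; the magnesium-chelated tetrahedral adduct persists until work-up, so addition should stop at the ketone, and a modest excess of 6 at 0 °C offsets competing enolisation of the arylacetamide.

Step 4
Reactants: 7 13-[(tert-butyldiphenylsilyl)oxy]-1-(3,5-dimethoxyphenyl)tridecan-2-one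
Product: 8 racemic 13-[(tert-butyldiphenylsilyl)oxy]-1-(3,5-dimethoxyphenyl)tridecan-2-ol
Conditions: NaBH4, MeOH/THF, 0 °C
Reagents that add atoms: none
Why: Borohydride reduction of a ketone; the new carbinol centre forms without control and is meant to be racemic, since it serves only as the directing group and is oxidised away in step 7.

Step 5
Reactants: 8 racemic 13-[(tert-butyldiphenylsilyl)oxy]-1-(3,5-dimethoxyphenyl)tridecan-2-ol; 9 carbon monoxide
Product: 10 racemic 3-{11-[(tert-butyldiphenylsilyl)oxy]undecyl}-6,8-dimethoxyisochroman-1-one
Conditions: Pd(OAc)2 (10 mol %), N-acetylglycine (20 mol %), AgOAc (3 equiv), Li2CO3 (1 equiv), CO (1 atm), CH2Cl2, 110 °C, sealed tube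
Reagents that add atoms: none
Why: The hydroxyl of 8 binds divalent palladium as an alkoxide, and carboxylate-assisted concerted metalation–deprotonation of the ortho C–H bond gives a six-membered oxapalladacycle. CO (9) inserts into the aryl–palladium bond to give an aroyl palladium alkoxide, and C–O reductive elimination releases lactone 10 and zerovalent palladium, which two equivalents of AgOAc return to divalent palladium. The closest known reaction type is the palladium-catalysed hydroxyl-directed ortho C–H carbonylation of phenethyl alcohols to isochroman-1-ones with a mono-N-protected amino acid ligand. The one new ring is the six-membered δ-lactone, closed by acyl C–O bond formation on the tethered oxygen (reductive elimination from the acyl palladium alkoxide, formally a 6-exo-trig acyl capture), with the bond from C1 to the carbonyl carbon made in the same turnover. No stereocentre is created; the carbinol carbon is untouched and stays racemic, and the achiral ligand is chosen so that both enantiomers of 8 react at the same rate. The step needs site selectivity between the carbons ortho to the chain and the more nucleophilic carbon between the methoxy groups; the palladacycle can reach only the ortho carbons, and the mirror symmetry of the 3,5-dimethoxyphenyl ring makes these two identical, so only one lactone can form. It also needs chemoselectivity against β-hydride elimination of the secondary palladium alkoxide, which is supported by CO occupying the site that elimination requires and by the ligand-accelerated C–H cleavage on the electron-rich ring; the TBDPS ether offers no coordinating or acid-labile site.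

Step 6
Reactants: 10 racemic 3-{11-[(tert-butyldiphenylsilyl)oxy]undecyl}-6,8-dimethoxyisochroman-1-one
Product: 12 racemic benzyl 2-{13-[(tert-butyldiphenylsilyl)oxy]-2-hydroxytridecyl}-4,6-dimethoxybenzoate, via potassium carboxylate 11 (not isolated)
Conditions: KOH (1.2 equiv), THF/MeOH/H2O, 40 °C; CO2, evaporate; BnBr, DMF, rt; used without chromatography
Reagents that add atoms: potassium hydroxide, [K+].[OH-]; benzyl bromide, BrCc1ccccc1
Why: Saponification opens the lactone irreversibly to the carboxylate, and SN2 O-alkylation of that salt gives the ester without passing through the free hydroxy acid, which would close again; excess hydroxide is buffered with CO2 so that no alkoxide is present to re-form the lactone. The benzyl ester is chosen because the Lewis acid of step 8 removes it, so no basic ester hydrolysis is needed next to the later ketone.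

Step 7
Reactants: 12 racemic benzyl 2-{13-[(tert-butyldiphenylsilyl)oxy]-2-hydroxytridecyl}-4,6-dimethoxybenzoate
Product: 13 benzyl 2-{13-[(tert-butyldiphenylsilyl)oxy]-2-oxotridecyl}-4,6-dimethoxybenzoate
Conditions: Dess–Martin periodinane, NaHCO3, CH2Cl2, 0 °C → rt
Reagents that add atoms: none
Why: Dess–Martin oxidation of a secondary alcohol under buffered, neutral conditions; it removes the racemic stereocentre, ends the risk of relactonisation, and should not touch the electron-rich ring, the silyl ether or the ester.

Step 8
Reactants: 13 benzyl 2-{13-[(tert-butyldiphenylsilyl)oxy]-2-oxotridecyl}-4,6-dimethoxybenzoate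
Product: 14 2-{13-[(tert-butyldiphenylsilyl)oxy]-2-oxotridecyl}-6-hydroxy-4-methoxybenzoic acid
Conditions: BCl3 (4 equiv), pentamethylbenzene, CH2Cl2, −78 → 0 °C; aq. NaHCO3, then pH 3 at 0 °C
Reagents that add atoms: none
Why: BCl3 binds the ester carbonyl and the ortho methoxy oxygen in a six-membered chelate and chloride removes that methyl group (chelation-controlled O-demethylation ortho to a carbonyl), while the para methoxy group cannot chelate and stays. The same reagent cleaves the benzyl ester (Lewis-acid debenzylation) with pentamethylbenzene trapping the benzyl cation, and the boron salicylate chelate formed should shield the acid from the ketone until aqueous work-up; the TBDPS ether should tolerate the short cold exposure.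

Step 9
Reactants: 14 2-{13-[(tert-butyldiphenylsilyl)oxy]-2-oxotridecyl}-6-hydroxy-4-methoxybenzoic acid
Product: 15 2-hydroxy-6-(13-hydroxy-2-oxotridecyl)-4-methoxybenzoic acid
Conditions: Bu4NF (4 equiv), THF, rt; aq. citric acid, 0 °C
Reagents that add atoms: none
Why: Fluoride-mediated cleavage of the silyl ether, driven by Si–F bond formation; the substrate reacts as its carboxylate and phenoxide, which give the enolisable ketone nothing to acylate, and cold, mild acidification should avoid dehydration to the isocoumarin.

## Compound list

1 | 11-bromoundecan-1-ol | OCCCCCCCCCCCBr | starting material
2 | tert-butyl[(11-bromoundecyl)oxy]diphenylsilane | CC(C)(C)[Si](OCCCCCCCCCCCBr)(c1ccccc1)c1ccccc1 | intermediate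
3 | 3,5-dimethoxyphenylacetic acid | COc1cc(CC(=O)O)cc(OC)c1 | starting material
4 | 2-(3,5-dimethoxyphenyl)-1-(1H-imidazol-1-yl)ethan-1-one (acyl imidazole, not isolated) | COc1cc(CC(=O)n2ccnc2)cc(OC)c1 | intermediate
5 | 2-(3,5-dimethoxyphenyl)-N-methoxy-N-methylacetamide | COc1cc(CC(=O)N(C)OC)cc(OC)c1 | intermediate
6 | {11-[(tert-butyldiphenylsilyl)oxy]undecyl}magnesium bromide (Grignard reagent, not isolated) | CC(C)(C)[Si](OCCCCCCCCCCC[Mg]Br)(c1ccccc1)c1ccccc1 | intermediate
7 | 13-[(tert-butyldiphenylsilyl)oxy]-1-(3,5-dimethoxyphenyl)tridecan-2-one | COc1cc(OC)cc(CC(=O)CCCCCCCCCCCO[Si](c2ccccc2)(c2ccccc2)C(C)(C)C)c1 | intermediate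
8 | racemic 13-[(tert-butyldiphenylsilyl)oxy]-1-(3,5-dimethoxyphenyl)tridecan-2-ol | COc1cc(OC)cc(CC(O)CCCCCCCCCCCO[Si](c2ccccc2)(c2ccccc2)C(C)(C)C)c1 | intermediate
9 | carbon monoxide | [C-]#[O+] | starting material
10 | racemic 3-{11-[(tert-butyldiphenylsilyl)oxy]undecyl}-6,8-dimethoxyisochroman-1-one | COc1cc(OC)c2c(c1)CC(CCCCCCCCCCCO[Si](c1ccccc1)(c1ccccc1)C(C)(C)C)OC2=O | intermediate
11 | racemic potassium 2-{13-[(tert-butyldiphenylsilyl)oxy]-2-hydroxytridecyl}-4,6-dimethoxybenzoate (not isolated) | COc1cc(OC)c(C(=O)[O-])c(CC(O)CCCCCCCCCCCO[Si](c2ccccc2)(c2ccccc2)C(C)(C)C)c1.[K+] | intermediate
12 | racemic benzyl 2-{13-[(tert-butyldiphenylsilyl)oxy]-2-hydroxytridecyl}-4,6-dimethoxybenzoate | COc1cc(OC)c(C(=O)OCc2ccccc2)c(CC(O)CCCCCCCCCCCO[Si](c2ccccc2)(c2ccccc2)C(C)(C)C)c1 | intermediate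
13 | benzyl 2-{13-[(tert-butyldiphenylsilyl)oxy]-2-oxotridecyl}-4,6-dimethoxybenzoate | COc1cc(OC)c(C(=O)OCc2ccccc2)c(CC(=O)CCCCCCCCCCCO[Si](c2ccccc2)(c2ccccc2)C(C)(C)C)c1 | intermediate
14 | 2-{13-[(tert-butyldiphenylsilyl)oxy]-2-oxotridecyl}-6-hydroxy-4-methoxybenzoic acid | COc1cc(O)c(C(=O)O)c(CC(=O)CCCCCCCCCCCO[Si](c2ccccc2)(c2ccccc2)C(C)(C)C)c1 | intermediate
15 | 2-hydroxy-6-(13-hydroxy-2-oxotridecyl)-4-methoxybenzoic acid | COc1cc(O)c(C(=O)O)c(CC(=O)CCCCCCCCCCCO)c1 | target

## Step count and risk

Total step count: 9. Longest linear sequence: 8 steps (1 → 2 → 7 → 8 → 10 → 12 → 13 → 14 → 15; the branch from 3 through 5 is equally long).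

Step 5 (key step). The most likely failure is β-hydride elimination from the secondary palladium alkoxide, which would oxidise the directing alcohol back to the ketone level and stop the cycle. Palladation at a carbon flanked by the chain and a methoxy group may also be slow, and CO may reduce the catalyst to metallic palladium before turnover. The fallback replaces C–H activation by a carbon–halogen bond and sets out from 8. Electrophilic bromination with NBS in MeCN at 0 °C should go ortho to the chain, the carbon between the methoxy groups being the more hindered, and give racemic 1-(2-bromo-3,5-dimethoxyphenyl)-13-[(tert-butyldiphenylsilyl)oxy]tridecan-2-ol F1. Classical palladium-catalysed intramolecular alkoxycarbonylation of this aryl bromide (Pd(OAc)2, Xantphos, Et3N, CO at 1 atm, toluene, 100 °C) should then close the same lactone, and the route is rejoined at 10.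

Step 6. The lactone may re-form by attack of the secondary hydroxyl on the new ester before the oxidation. Hydroxide may also erode the silyl ether, and hydrolysis of the hindered, electron-rich lactone may be incomplete. The fallback avoids any hydroxy ester and sets out from 10. Aminolysis with the aluminium amide made from AlMe3 and morpholine should give the tertiary amide racemic (2-{13-[(tert-butyldiphenylsilyl)oxy]-2-hydroxytridecyl}-4,6-dimethoxyphenyl)(morpholin-4-yl)methanone F2, which does not relactonise under neutral conditions. Dess–Martin oxidation should give 13-[(tert-butyldiphenylsilyl)oxy]-1-[3,5-dimethoxy-2-(morpholine-4-carbonyl)phenyl]tridecan-2-one F3. Warming F3 in acetic acid should close the enol lactone with loss of morpholine to 3-{11-[(tert-butyldiphenylsilyl)oxy]undecyl}-6,8-dimethoxy-1H-isochromen-1-one F4. Aqueous KOH opens this enol lactone directly to the keto carboxylate, and alkylation with BnBr in DMF rejoins the route at 13, bypassing 12 and step 7.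

Step 8. The freed keto acid may undergo dehydrative closure onto its enol under the Lewis acid. Cleavage of the benzyl ester may be incomplete, the benzyl cation may alkylate the electron-rich ring, and the silyl ether may be partly lost. The fallback turns the first of these into the route and sets out from 13. After the BCl3 treatment the crude material would be heated with p-TsOH in toluene to complete the closure to 3-{11-[(tert-butyldiphenylsilyl)oxy]undecyl}-8-hydroxy-6-methoxy-1H-isochromen-1-one F5, a stable chelated phenol that is easy to purify. Alkaline opening of this enol lactone (LiOH, aqueous THF, 40 °C) and cold acidification should return the keto acid, rejoining the route at 14.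

Step 3. The Grignard reagent may deprotonate the acidic benzylic position of 5 in competition with addition, and Wurtz coupling may consume the bromide while 6 is formed. The fallback reverses the polarity of the C–C bond formation and sets out from 2. Grignard reagent 6 is formylated with DMF to 12-[(tert-butyldiphenylsilyl)oxy]dodecanal F6. The benzylic nucleophile (3,5-dimethoxybenzyl)magnesium chloride F7, made from purchased 3,5-dimethoxybenzyl chloride and Mg in THF at 0 °C, is then added to F6. This gives the carbinol directly and rejoins the route at 8, bypassing 5, 7 and step 4. It is kept as a fallback because benzylic Grignard reagents homocouple easily.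

## Further compounds

F1 | step 5 | racemic 1-(2-bromo-3,5-dimethoxyphenyl)-13-[(tert-butyldiphenylsilyl)oxy]tridecan-2-ol | COc1cc(OC)c(Br)c(CC(O)CCCCCCCCCCCO[Si](c2ccccc2)(c2ccccc2)C(C)(C)C)c1
F2 | step 6 | racemic (2-{13-[(tert-butyldiphenylsilyl)oxy]-2-hydroxytridecyl}-4,6-dimethoxyphenyl)(morpholin-4-yl)methanone | COc1cc(OC)c(C(=O)N2CCOCC2)c(CC(O)CCCCCCCCCCCO[Si](c2ccccc2)(c2ccccc2)C(C)(C)C)c1
F3 | step 6 | 13-[(tert-butyldiphenylsilyl)oxy]-1-[3,5-dimethoxy-2-(morpholine-4-carbonyl)phenyl]tridecan-2-one | COc1cc(OC)c(C(=O)N2CCOCC2)c(CC(=O)CCCCCCCCCCCO[Si](c2ccccc2)(c2ccccc2)C(C)(C)C)c1
F4 | step 6 | 3-{11-[(tert-butyldiphenylsilyl)oxy]undecyl}-6,8-dimethoxy-1H-isochromen-1-one | COc1cc(OC)c2c(c1)C=C(CCCCCCCCCCCO[Si](c1ccccc1)(c1ccccc1)C(C)(C)C)OC2=O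
F5 | step 8 | 3-{11-[(tert-butyldiphenylsilyl)oxy]undecyl}-8-hydroxy-6-methoxy-1H-isochromen-1-one | COc1cc(O)c2c(c1)C=C(CCCCCCCCCCCO[Si](c1ccccc1)(c1ccccc1)C(C)(C)C)OC2=O
F6 | step 3 | 12-[(tert-butyldiphenylsilyl)oxy]dodecanal | O=CCCCCCCCCCCCO[Si](c1ccccc1)(c1ccccc1)C(C)(C)C
F7 | step 3 | (3,5-dimethoxybenzyl)magnesium chloride | COc1cc(C[Mg]Cl)cc(OC)c1
A1 | alternative 1 | 6-{5-[2-(11-{[tert-butyl(dimethyl)silyl]oxy}undecyl)-1,3-dioxolan-2-yl]-2,4-dioxopentyl}-2,2-dimethyl-4H-1,3-dioxin-4-one | CC1(C)OC(=O)C=C(CC(=O)CC(=O)CC2(CCCCCCCCCCCO[Si](C)(C)C(C)(C)C)OCCO2)O1
A2 | alternative 1 | 5-{[2-(11-{[tert-butyl(dimethyl)silyl]oxy}undecyl)-1,3-dioxolan-2-yl]methyl}-7-hydroxy-2,2-dimethyl-4H-1,3-benzodioxin-4-one | CC1(C)OC(=O)c2c(CC3(CCCCCCCCCCCO[Si](C)(C)C(C)(C)C)OCCO3)cc(O)cc2O1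
A3 | alternative 2 | 2,4-dimethoxybenzoic acid | COc1ccc(C(=O)O)c(OC)c1
A4 | alternative 2 | 13-{[tert-butyl(dimethyl)silyl]oxy}-1-[dimethyl(oxo)-λ6-sulfanylidene]tridecan-2-one | CS(C)(=O)=CC(=O)CCCCCCCCCCCO[Si](C)(C)C(C)(C)C
A5 | alternative 2 | 3-(11-{[tert-butyl(dimethyl)silyl]oxy}undecyl)-6,8-dimethoxy-1H-isochromen-1-one | COc1cc(OC)c2c(c1)C=C(CCCCCCCCCCCO[Si](C)(C)C(C)(C)C)OC2=O
A6 | alternative 3 | 1,3-dimethoxy-1-(trimethylsilyloxy)buta-1,3-diene | COC(=C)C=C(OC)O[Si](C)(C)C
A7 | alternative 3 | methyl 4-[2-(11-{[tert-butyl(dimethyl)silyl]oxy}undecyl)-1,3-dithian-2-yl]but-2-ynoate | COC(=O)C#CCC1(CCCCCCCCCCCO[Si](C)(C)C(C)(C)C)SCCCS1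
A8 | alternative 3 | methyl 2-{[2-(11-{[tert-butyl(dimethyl)silyl]oxy}undecyl)-1,3-dithian-2-yl]methyl}-6-hydroxy-4-methoxybenzoate | COC(=O)c1c(O)cc(OC)cc1CC1(CCCCCCCCCCCO[Si](C)(C)C(C)(C)C)SCCCS1
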